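A direct plan would buy the seven-membered ring as 3-methylcyclohept-2-en-1-one (A1) and would set C1 by asymmetric conjugate addition of a butenyl Grignard reagent (Cu(OTf)2, chiral carbene ligand). Numbering used throughout: C1 angular-methyl carbon, C2, C3, C4 isopropyl carbinol, C5 ring-fusion CH, C6 ester carbon, C7, C8 methyl carbinol, C9=C10 ring alkene.
Ozonolysis to an ester, two dehydrogenations and a Me2CuLi addition with Saegusa oxidation would then give dienone ester A2.
A Dieckmann condensation would close the five-membered ring (bond C4–C5) and, in the same flask, O-silylation and i-PrMgCl/CeCl3 addition would give ketol A3.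
Directed reduction at C6, hydroxyl-directed epoxidation (VO(acac)2) to A4, hydride opening, esterification at C6 and release of the phenol would end the route.
Weak point one, the way from A1 to A2: four steps of oxidation-state changes and methyl transfer would build only a methylcycloheptadienone, and the regiochemistry of the quinone dehydrogenation on a seven-membered enone is not secured.
Weak point two, the one-flask ring closure and isopropyl addition to A3: it would have to tell C4 from C6 of a 1,3-diketone through a silyl shift, choose a face of a flat bicycle and spare a tertiary aldol, and C5 would be corrected only by epimerisation.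
Weak point three, the hydride opening of vinyl epoxide A4: attack at the secondary, non-allylic carbon would compete with allylic and SN2′ delivery, late and on precious material.

**Retrosynthetic overview**
Feature used: in the seven-membered ring (C1, C5, C6, C7, C8, C9, C10) the cis C9=C10 alkene stands between the quaternary C1 and C8, next to the ring-fusion bond C1–C5. This is the imprint of a vinylcyclopropane–alkyne (5+2) cycloaddition, with C1=C10 as the alkene, C9/C8/C7 as the cyclopropane and C5≡C6 as the alkyne on a C2–C3–C4 tether.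
Key disconnection: bonds C1–C5 and C6–C7, with C7–C9 of the cyclopropane cut. The five- and the seven-membered ring close in the same step from the acyclic, achiral ynone 8 (four steps from cyclopropanecarbaldehyde), and the catalyst [Rh(BINAP)]SbF6 sets C1.
On the bicycle the stereocentres follow one by one: C4 by i-PrMgCl/CeCl3 addition anti to the angular methyl, C5 by equilibration once the C6–Si bond is oxidised to the ketone, C6 by hydroxyl-directed reduction, and C8 by allylic oxidation and methyl addition after the ester is in place.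
The design needs no redox run-up to a cycloheptadienone, puts no 1,3-diketone under a nucleophile (C6 stays a C–Si bond until C4 is set) and contains no vinyl epoxide.
Key step: step 5

Assumption: the sense of induction of the BINAP complex in step 5 has to be found by experiment (the enantiomer that gives 9 is meant), and benzyl(ethynyl)dimethylsilane 6 is taken as purchasable.

**Route**

Step 1
Reactants: 1 cyclopropanecarbaldehyde
Product: 2 1-cyclopropyl-2-methylprop-2-en-1-ol (racemic)
Conditions: CH2=C(CH3)MgBr, THF, 0 °C; aq. NH4Cl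
Reagents that add atoms: isopropenylmagnesium bromide (CC(=C)[Mg]Br)
Why: Grignard 1,2-addition to an unhindered aldehyde, in which the carbinol stereocentre is left racemic on purpose because the next step destroys it.

Step 2
Reactants: 2 1-cyclopropyl-2-methylprop-2-en-1-ol
Product: 4 ethyl (4E)-5-cyclopropyl-4-methylpent-4-enoate, via mixed ketene acetal 3 (not isolated)
Conditions: CH3C(OEt)3 (excess), EtCO2H (cat.), 140 °C, EtOH distilled off
Reagents that add atoms: triethyl orthoacetate (CCOC(C)(OCC)OCC)
Why: Johnson–Claisen rearrangement of the ketene acetal formed in the flask, through a chair transition state with the cyclopropyl group equatorial, should move the acetate unit to the alkene terminus and give the E trisubstituted alkene (cyclopropyl trans to the new chain), with no stereocentre left.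

Step 3
Reactants: 4 ethyl (4E)-5-cyclopropyl-4-methylpent-4-enoate
Product: 5 (4E)-5-cyclopropyl-N-methoxy-N,4-dimethylpent-4-enamide
Conditions: MeNH(OMe)·HCl, i-PrMgCl, THF, −20 → 0 °C
Reagents that add atoms: N,O-dimethylhydroxylamine hydrochloride (CNOC.Cl)
Why: aminolysis of the ester by the chloromagnesium amide (Weinreb amide synthesis) should touch neither the alkene nor the cyclopropane.

Step 4
Reactants: 5 (4E)-5-cyclopropyl-N-methoxy-N,4-dimethylpent-4-enamide; 6 benzyl(ethynyl)dimethylsilane
Product: 8 (6E)-1-[benzyl(dimethyl)silyl]-7-cyclopropyl-6-methylhept-6-en-1-yn-3-one, via lithium acetylide 7 (not isolated)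
Conditions: 6, n-BuLi, THF, −78 °C; then 5, −78 → 0 °C; aq. NH4Cl
Reagents that add atoms: none
Why: Weinreb ketone synthesis, in which the lithium acetylide adds once and the chelated tetrahedral intermediate collapses only on work-up, should give the ynone without over-addition and without change of the E alkene.

Step 5
Reactants: 8 (6E)-1-[benzyl(dimethyl)silyl]-7-cyclopropyl-6-methylhept-6-en-1-yn-3-one
Product: 9 (3aR)-8-[benzyl(dimethyl)silyl]-3a-methyl-3,3a,6,7-tetrahydroazulen-1(2H)-one
Conditions: [Rh(BINAP)]SbF6 (10 mol %, ligand of the handedness that delivers the 3aR ketone), ClCH2CH2Cl, 40 → 70 °C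
Reagents that add atoms: none
Why: The cationic monovalent rhodium complex binds the ynone alkyne and the trisubstituted alkene of 8 and undergoes oxidative cyclometalation that joins C5 to C1, which closes the five-membered ring in the exo mode at both π-bonds through the C2–C3–C4 tether. The cyclopropylcarbinyl–rhodium unit then opens the C9–C7 bond of the cyclopropane with release of its strain to an eight-membered rhodacycle, and reductive elimination of the C6–C7 bond closes the seven-membered ring and leaves the cis C9=C10 alkene and the C5=C6 alkenylsilane. The closest known reaction type is the intramolecular (5+2) cycloaddition of tethered alkyne–vinylcyclopropanes under monovalent rhodium catalysis, which is known with conjugated and silylated alkynes, with alkenes that carry a methyl group at the tether carbon (angular quaternary carbon) and, with BINAP-type ligands, in enantioselective form. C1 is the only stereocentre that forms, and the chiral diphosphine controls it by selecting the face of the E alkene that enters the rhodacycle. The step needs cycloaddition to outrun plain ring opening of the vinylcyclopropane and oligomerisation of the alkyne, which the short tether, the activated ynone and the silyl cap should secure. The regiochemistry is fixed by the tether, and the two cyclopropane CH2 groups are equivalent.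

Step 6
Reactants: 9 (3aR)-8-[benzyl(dimethyl)silyl]-3a-methyl-3,3a,6,7-tetrahydroazulen-1(2H)-one
Product: 10 (1R,3aR)-8-[benzyl(dimethyl)silyl]-3a-methyl-1-(propan-2-yl)-1,2,3,3a,6,7-hexahydroazulen-1-ol
Conditions: i-PrMgCl, CeCl3, THF, −78 °C; aq. NH4Cl
Reagents that add atoms: isopropylmagnesium chloride (CC(C)[Mg]Cl)
Why: organocerium 1,2-addition to the enone (cerium suppresses enolisation and β-hydride reduction, and the silylated C6 is closed to conjugate addition) should take place on the α face of the C4 carbonyl, anti to the pseudo-axial C1 methyl group that stands 1,3 to it, which sets C4 with the hydroxyl β and the isopropyl group α.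

Step 7
Reactants: 10 (1R,3aR)-8-[benzyl(dimethyl)silyl]-3a-methyl-1-(propan-2-yl)-1,2,3,3a,6,7-hexahydroazulen-1-ol
Product: 12 (3R,3aR,8aR)-3-hydroxy-8a-methyl-3-(propan-2-yl)-2,3,3a,5,6,8a-hexahydroazulen-4(1H)-one, via alkenylsilanol 11 (not isolated)
Conditions: Bu4NF, THF, 0 °C; then H2O2 (30 %), KHCO3, MeOH, 23 °C
Reagents that add atoms: hydrogen peroxide (OO)
Why: Tamao–Fleming oxidation, in which fluoride removes the benzyl group from silicon and basic hydrogen peroxide oxidises the alkenylsilanol to the enol of the C6 ketone, should end, by protonation or by equilibration under the hydrogencarbonate conditions, at the trans-fused ketol (H-5 α), the C5 epimer in which C6 is anti to the isopropyl group on C4 and the C4 hydroxyl can hydrogen-bond to the new carbonyl.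

Step 8
Reactants: 12 (3R,3aR,8aR)-3-hydroxy-8a-methyl-3-(propan-2-yl)-2,3,3a,5,6,8a-hexahydroazulen-4(1H)-one
Product: 13 (3R,3aS,4S,8aR)-8a-methyl-3-(propan-2-yl)-1,2,3,3a,4,5,6,8a-octahydroazulene-3,4-diol
Conditions: Me4NBH(OAc)3, AcOH/MeCN, −30 °C
Reagents that add atoms: none
Why: Evans–Saksena reduction, in which the C4 hydroxyl exchanges onto boron and delivers hydride within the molecule to the β face of the C6 carbonyl, should give the 1,3-anti diol with the 6α hydroxyl.

Step 9
Reactants: 13 (3R,3aS,4S,8aR)-8a-methyl-3-(propan-2-yl)-1,2,3,3a,4,5,6,8a-octahydroazulene-3,4-diol; 14 4-{[tert-butyl(dimethyl)silyl]oxy}benzoic acid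
Product: 15 (3R,3aS,4S,8aR)-3-hydroxy-8a-methyl-3-(propan-2-yl)-1,2,3,3a,4,5,6,8a-octahydroazulen-4-yl 4-{[tert-butyl(dimethyl)silyl]oxy}benzoate
Conditions: DIC, DMAP (cat.), CH2Cl2, 23 °C
Reagents that add atoms: none
Why: Steglich esterification should acylate only the secondary C6 hydroxyl, the tertiary C4 hydroxyl being inert under these conditions, and touches no stereocentre.

Step 10
Reactants: 15 (3R,3aS,4S,8aR)-3-hydroxy-8a-methyl-3-(propan-2-yl)-1,2,3,3a,4,5,6,8a-octahydroazulen-4-yl 4-{[tert-butyl(dimethyl)silyl]oxy}benzoate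
Product: 16 (3R,3aS,4S,8aR)-3-hydroxy-8a-methyl-6-oxo-3-(propan-2-yl)-1,2,3,3a,4,5,6,8a-octahydroazulen-4-yl 4-{[tert-butyl(dimethyl)silyl]oxy}benzoate
Conditions: CrO3, 3,5-dimethylpyrazole, CH2Cl2, −20 °C
Reagents that add atoms: chromium trioxide (O=[Cr](=O)=O)
Why: allylic oxidation with the CrO3–3,5-dimethylpyrazole complex can only attack C8, the one allylic methylene of the C9=C10 alkene because C1 is quaternary, and its non-basic medium should spare the β-aroyloxy ketone that results and every stereocentre.

Step 11
Reactants: 16 (3R,3aS,4S,8aR)-3-hydroxy-8a-methyl-6-oxo-3-(propan-2-yl)-1,2,3,3a,4,5,6,8a-octahydroazulen-4-yl 4-{[tert-butyl(dimethyl)silyl]oxy}benzoate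
Product: 17 (3R,3aS,4S,6R,8aR)-3,6-dihydroxy-6,8a-dimethyl-3-(propan-2-yl)-1,2,3,3a,4,5,6,8a-octahydroazulen-4-yl 4-{[tert-butyl(dimethyl)silyl]oxy}benzoate
Conditions: MeMgBr, CeCl3, THF, −78 °C; AcOH quench at −78 °C
Reagents that add atoms: methylmagnesium bromide (C[Mg]Br)
Why: organocerium 1,2-addition to the cycloheptenone (weakly basic, so that neither enolisation with loss of the benzoate nor attack on the hindered aryl ester should compete) should bring the methyl group to the β face of C8, anti to the pseudo-axial C7–H bond and on the side of the out-of-plane C6, the torsionally favoured axial-type path of cycloalkenone additions, which places the C8 hydroxyl α, cis to the C6 ester.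

Step 12
Reactants: 17 (3R,3aS,4S,6R,8aR)-3,6-dihydroxy-6,8a-dimethyl-3-(propan-2-yl)-1,2,3,3a,4,5,6,8a-octahydroazulen-4-yl 4-{[tert-butyl(dimethyl)silyl]oxy}benzoate
Product: 18 (3R,3aS,4S,6R,8aR)-3,6-dihydroxy-6,8a-dimethyl-3-(propan-2-yl)-1,2,3,3a,4,5,6,8a-octahydroazulen-4-yl 4-hydroxybenzoate (CNP0280165.4)
Conditions: Bu4NF, AcOH, THF, 0 °C
Reagents that add atoms: none
Why: buffered fluoride cleaves the aryl silyl ether far faster than it attacks the hindered secondary benzoate or ionises the tertiary allylic alcohol, so the phenol is released without change at any stereocentre.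

**Compound list**

1 | cyclopropanecarbaldehyde | O=CC1CC1 | starting material
2 | 1-cyclopropyl-2-methylprop-2-en-1-ol (racemic) | CC(=C)C(O)C1CC1 | intermediate
3 | 1-cyclopropyl-2-methylprop-2-en-1-yl 1-ethoxyethenyl ether (mixed ketene acetal) | C=C(OCC)OC(C1CC1)C(C)=C | intermediate
4 | ethyl (4E)-5-cyclopropyl-4-methylpent-4-enoate | CCOC(=O)CC/C(C)=C/C1CC1 | intermediate
5 | (4E)-5-cyclopropyl-N-methoxy-N,4-dimethylpent-4-enamide | CON(C)C(=O)CC/C(C)=C/C1CC1 | intermediate
6 | benzyl(ethynyl)dimethylsilane | C#C[Si](C)(C)Cc1ccccc1 | starting material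
7 | lithium [benzyl(dimethyl)silyl]acetylide | [Li]C#C[Si](C)(C)Cc1ccccc1 | intermediate
8 | (6E)-1-[benzyl(dimethyl)silyl]-7-cyclopropyl-6-methylhept-6-en-1-yn-3-one | O=C(C#C[Si](C)(C)Cc1ccccc1)CC/C(C)=C/C1CC1 | intermediate
9 | (3aR)-8-[benzyl(dimethyl)silyl]-3a-methyl-3,3a,6,7-tetrahydroazulen-1(2H)-one (C4 ketone, C5=C6–Si, C9=C10, C1 quaternary) | O=C1CC[C@]2(C)C=CCCC([Si](C)(C)Cc3ccccc3)=C21 | intermediate
10 | (1R,3aR)-8-[benzyl(dimethyl)silyl]-3a-methyl-1-(propan-2-yl)-1,2,3,3a,6,7-hexahydroazulen-1-ol (C4: OH β, isopropyl α) | CC(C)[C@]1(O)CC[C@]2(C)C=CCCC([Si](C)(C)Cc3ccccc3)=C21 | intermediate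
11 | (1R,3aR)-8-[hydroxy(dimethyl)silyl]-3a-methyl-1-(propan-2-yl)-1,2,3,3a,6,7-hexahydroazulen-1-ol | CC(C)[C@]1(O)CC[C@]2(C)C=CCCC([Si](C)(C)O)=C21 | intermediate
12 | (3R,3aR,8aR)-3-hydroxy-8a-methyl-3-(propan-2-yl)-2,3,3a,5,6,8a-hexahydroazulen-4(1H)-one (trans-fused ketol, H-5 α) | CC(C)[C@]1(O)CC[C@]2(C)C=CCCC(=O)[C@H]21 | intermediate
13 | (3R,3aS,4S,8aR)-8a-methyl-3-(propan-2-yl)-1,2,3,3a,4,5,6,8a-octahydroazulene-3,4-diol (4β,6α-diol, no methyl on C8) | CC(C)[C@]1(O)CC[C@]2(C)C=CCC[C@H](O)[C@H]21 | intermediate
14 | 4-{[tert-butyl(dimethyl)silyl]oxy}benzoic acid | CC(C)(C)[Si](C)(C)Oc1ccc(cc1)C(=O)O | starting material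
15 | (3R,3aS,4S,8aR)-3-hydroxy-8a-methyl-3-(propan-2-yl)-1,2,3,3a,4,5,6,8a-octahydroazulen-4-yl 4-{[tert-butyl(dimethyl)silyl]oxy}benzoate | CC(C)[C@]1(O)CC[C@]2(C)C=CCC[C@H](OC(=O)c3ccc(O[Si](C)(C)C(C)(C)C)cc3)[C@H]21 | intermediate
16 | (3R,3aS,4S,8aR)-3-hydroxy-8a-methyl-6-oxo-3-(propan-2-yl)-1,2,3,3a,4,5,6,8a-octahydroazulen-4-yl 4-{[tert-butyl(dimethyl)silyl]oxy}benzoate (C8 ketone) | CC(C)[C@]1(O)CC[C@]2(C)C=CC(=O)C[C@H](OC(=O)c3ccc(O[Si](C)(C)C(C)(C)C)cc3)[C@H]21 | intermediate
17 | (3R,3aS,4S,6R,8aR)-3,6-dihydroxy-6,8a-dimethyl-3-(propan-2-yl)-1,2,3,3a,4,5,6,8a-octahydroazulen-4-yl 4-{[tert-butyl(dimethyl)silyl]oxy}benzoate | CC(C)[C@]1(O)CC[C@]2(C)C=C[C@](C)(O)C[C@H](OC(=O)c3ccc(O[Si](C)(C)C(C)(C)C)cc3)[C@H]21 | intermediate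
18 | (3R,3aS,4S,6R,8aR)-3,6-dihydroxy-6,8a-dimethyl-3-(propan-2-yl)-1,2,3,3a,4,5,6,8a-octahydroazulen-4-yl 4-hydroxybenzoate (CNP0280165.4) | CC(C)[C@]1(O)CC[C@]2(C)C=C[C@](C)(O)C[C@H](OC(=O)c3ccc(O)cc3)[C@H]21 | target

Total step count: 12. Longest linear sequence: 12 steps (1 → 18).

**Steps most likely to fail**

Step 5. The cyclometalation may be slow at the trisubstituted alkene, so that plain ring opening of the vinylcyclopropane takes over, or the chiral complex may induce poorly at the quaternary carbon. The fallback would set C4 first with a reagent and let it steer C1. Setting out from amide 5, i-PrMgCl would give (6E)-7-cyclopropyl-2,6-dimethylhept-6-en-3-one F1. Enantioselective addition of the zinc acetylide of 6 (Me2Zn, Ti(Oi-Pr)4, the BINOL enantiomer that gives the 3R alcohol) would give (3R,6E)-1-[benzyl(dimethyl)silyl]-7-cyclopropyl-6-methyl-3-(propan-2-yl)hept-6-en-1-yn-3-ol F2. Its (5+2) cycloaddition with the achiral complex [Rh(CO)2Cl]2 in toluene at 110 °C would then form C1 under 1,3-induction from C4 (isopropyl anti to the new angular methyl) and would come back to the route at 10.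

Step 11. Methyl transfer may go to the α face of the C8 carbonyl, or the β-aroyloxy ketone may enolise and lose the benzoate. The fallback would deliver oxygen, not carbon, to C8 under non-basic conditions. Setting out from enone 16, Lombardo methylenation (Zn, CH2Br2, TiCl4, THF/CH2Cl2, 0 °C) would give (3R,3aS,4S,8aR)-3-hydroxy-8a-methyl-6-methylidene-3-(propan-2-yl)-1,2,3,3a,4,5,6,8a-octahydroazulen-4-yl 4-{[tert-butyl(dimethyl)silyl]oxy}benzoate F3. Mukaiyama hydration (Co(acac)2, PhSiH3, O2, i-PrOH) would turn the methylene carbon into the methyl group and let the tertiary C8 radical take up oxygen on the α face, anti to the angular methyl, which returns to 17.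

Step 6. Isopropyl transfer may show poor facial selectivity at C4, because the two faces differ only by the C1 methyl group against the ring carbon C10. The fallback would correct C4 by equilibration after step 7 and not in the addition. Setting out from 10 as its mixture of C4 epimers, step 7 would give ketol 12 together with (3S,8aR)-3-hydroxy-8a-methyl-3-(propan-2-yl)-2,3,3a,5,6,8a-hexahydroazulen-4(1H)-one F4 (C4 epimer, either configuration at C5). Base (DBU, toluene, 23 °C) would open F4 by retro-aldol reaction to (3S)-3-methyl-3-(4-methyl-3-oxopentyl)cyclohept-4-en-1-one F5. Reclosure would funnel the material into the most stable ketol, 12 (isopropyl anti to C6 and to the angular methyl, hydroxyl hydrogen-bonded, trans ring fusion), where the route is rejoined.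

**Further compounds**

F1 | step 5 | (6E)-7-cyclopropyl-2,6-dimethylhept-6-en-3-one | CC(C)C(=O)CC/C(C)=C/C1CC1
F2 | step 5 | (3R,6E)-1-[benzyl(dimethyl)silyl]-7-cyclopropyl-6-methyl-3-(propan-2-yl)hept-6-en-1-yn-3-ol | CC(C)[C@@](O)(C#C[Si](C)(C)Cc1ccccc1)CC/C(C)=C/C1CC1
F3 | step 11 | (3R,3aS,4S,8aR)-3-hydroxy-8a-methyl-6-methylidene-3-(propan-2-yl)-1,2,3,3a,4,5,6,8a-octahydroazulen-4-yl 4-{[tert-butyl(dimethyl)silyl]oxy}benzoate | CC(C)[C@]1(O)CC[C@]2(C)C=CC(=C)C[C@H](OC(=O)c3ccc(O[Si](C)(C)C(C)(C)C)cc3)[C@H]21
F4 | step 6 | (3S,8aR)-3-hydroxy-8a-methyl-3-(propan-2-yl)-2,3,3a,5,6,8a-hexahydroazulen-4(1H)-one (C4 epimer of 12, C5 not defined) | CC(C)[C@@]1(O)CC[C@]2(C)C=CCCC(=O)C21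
F5 | step 6 | (3S)-3-methyl-3-(4-methyl-3-oxopentyl)cyclohept-4-en-1-one | CC(C)C(=O)CC[C@]1(C)C=CCCC(=O)C1
A1 | direct plan | 3-methylcyclohept-2-en-1-one | CC1=CC(=O)CCCC1
A2 | direct plan | methyl 3-[(1S)-1,5-dimethyl-3-oxocyclohepta-4,6-dien-1-yl]propanoate | COC(=O)CC[C@]1(C)C=CC(C)=CC(=O)C1
A3 | direct plan | 4β-hydroxy-5αH-dauca-7,9-dien-6-one | CC(C)[C@]1(O)CC[C@]2(C)C=CC(C)=CC(=O)[C@H]21
A4 | direct plan | 7α,8α-epoxy-5αH-dauc-9-ene-4β,6α-diol | CC(C)[C@]1(O)CC[C@]2(C)C=C[C@]3(C)O[C@@H]3[C@H](O)[C@H]21
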